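## Retrosynthetic overview

1. The 6β‑acetate is installed last: α‑epoxide of the Δ6 enol acetate, then a thermal 1,2‑acyloxy shift with inversion at C6 on the rigid tetracycle.
2. The C13 carbinol comes from exo‑face radical (MHAT) hydration of the Δ12 olefin of the tetracycle, so C13 is left uncontrolled until the cage exists.
3. Rings C (cyclobutane) and D (cyclopentane), with C8, C9 and C14, come from one intramolecular enone–olefin [2+2] photocycloaddition of 13‑hydroxylabda‑8,14‑dien‑7‑one (both C13 epimers).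
4. The photosubstrate comes from vinyl addition to 14,15‑dinorlabd‑8‑ene‑7,13‑dione, made by dehydration and allylic oxidation of the C18 ketol from (−)‑sclareol.
5. Ring order: A/B (C5, C10) from the chiral pool; C and D closed together; then C13; then C6.

Assumption: commercial (−)‑sclareol is the natural (5S,8R,9R,10S,13R) enantiomer; its 13R carbinol is the wrong one for the target (13S), so the side‑chain carbinol is cut back to the ketone and rebuilt.

## Route

Step 1
Reactants: 1 (−)‑sclareol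
Product: 2 8α‑hydroxy‑14,15‑dinorlabdan‑13‑one
Conditions: KMnO4, MgSO4, acetone–H2O, 0 °C → rt
Reagents that add atoms: none
Why: Permanganate oxidative cleavage of the tertiary vinyl carbinol (dihydroxylation, then C13–C14 scission) leaves the methyl ketone and removes the acid‑ and Cr(VI)‑sensitive allylic alcohol, while C5, C8, C9 and C10 are untouched.

Step 2
Reactants: 2 8α‑hydroxy‑14,15‑dinorlabdan‑13‑one
Product: 3 14,15‑dinorlabd‑8‑en‑13‑one
Conditions: p‑TsOH·H2O (cat.), PhMe, reflux (Dean–Stark)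
Reagents that add atoms: none
Why: Acid‑catalysed E1 dehydration under equilibrating conditions gives the thermodynamically favoured tetrasubstituted Δ8(9) olefin (Saytzeff control), leaving C5 and C10 intact and making C8/C9 sp2 until step 5.

Step 3
Reactants: 3 14,15‑dinorlabd‑8‑en‑13‑one
Product: 4 14,15‑dinorlabd‑8‑ene‑7,13‑dione
Conditions: CrO3·3,5‑dimethylpyrazole, CH2Cl2, −20 °C
Reagents that add atoms: chromium trioxide (as its 3,5‑dimethylpyrazole complex), O=[Cr](=O)=O
Why: Chromium(VI) allylic oxidation of the tetrasubstituted olefin goes at the ring methylene C7 (axial C–H aligned with the π system, less hindered than C11) to give the enone without creating a stereocentre.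

Step 4
Reactants: 4 14,15‑dinorlabd‑8‑ene‑7,13‑dione
Product: 5 (13RS)‑13‑hydroxylabda‑8,14‑dien‑7‑one
Conditions: CH2=CHMgBr, THF, −78 → −40 °C; then H2O
Reagents that add atoms: vinylmagnesium bromide, C=C[Mg]Br
Why: Grignard 1,2‑addition is chemoselective for the unhindered methyl ketone over the hindered, conjugated, tetrasubstituted enone; C13 forms as both epimers on purpose because it is erased and reset in steps 6 and 7.

Step 5
Reactants: 5 (13RS)‑13‑hydroxylabda‑8,14‑dien‑7‑one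
Product: 6 (13RS)‑13‑hydroxy‑8α,15:9α,14‑dicyclolabdan‑7‑one
Conditions: hν (350 nm, Pyrex), degassed MeCN (3 mM), rt
Reagents that add atoms: none
Why: Key step, an intramolecular enone–olefin [2+2] photocycloaddition (rule of five: C9–C14 closes the five‑membered ring, then C8–C15 closes the cyclobutane) that forms rings C and D at once; the tether adds to the α‑face of the enone, anti to the axial C10 methyl, which fixes C8 (β‑CH3), C9 and C14 (cis‑fused), and both C13 epimers react alike.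

Step 6
Reactants: 6 (13RS)‑13‑hydroxy‑8α,15:9α,14‑dicyclolabdan‑7‑one
Product: 7 8α,15:9α,14‑dicyclolabd‑12‑en‑7‑one
Conditions: Burgess reagent, PhH, 50 °C
Reagents that add atoms: none
Why: Burgess dehydration (syn‑elimination of the sulfamate ester) of both tertiary alcohols gives mainly the trisubstituted Δ12 olefin and erases C13, and any regioisomeric olefin leads to the same tertiary C13 radical in step 7.

Step 7
Reactants: 7 8α,15:9α,14‑dicyclolabd‑12‑en‑7‑one
Product: 8 (13S)‑13‑hydroxy‑8α,15:9α,14‑dicyclolabdan‑7‑one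
Conditions: Co(acac)2 (cat.), PhSiH3, O2 (1 atm), THF, rt
Reagents that add atoms: dioxygen, O=O
Why: Mukaiyama (metal‑hydride HAT) hydration puts H on C12 and the planar tertiary C13 radical is trapped by O2 on the open convex face of the cis‑bicyclo[3.2.0]heptane, anti to the cyclobutane CH2, which gives the 13S alcohol (OH cis to H‑14).

Step 8
Reactants: 8 (13S)‑13‑hydroxy‑8α,15:9α,14‑dicyclolabdan‑7‑one
Product: 10 7‑acetoxy‑13‑(trimethylsilyloxy)‑8α,15:9α,14‑dicyclolabd‑6‑ene, via silyl ether 9 (not isolated)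
Conditions: LDA, THF, −78 °C; TMSCl, → 0 °C; LDA, −78 °C; Ac2O
Reagents that add atoms: chlorotrimethylsilane, C[Si](C)(C)Cl; acetic anhydride, CC(=O)OC(C)=O
Why: One‑pot O‑silylation of the lithium alkoxide is followed by kinetic enolisation (C6 is the only enolisable position because C8 is quaternary) and O‑acylation of the lithium enolate to give the Δ6 enol acetate without a new stereocentre.

Step 9
Reactants: 10 7‑acetoxy‑13‑(trimethylsilyloxy)‑8α,15:9α,14‑dicyclolabd‑6‑ene
Product: 13 CNP0330581.1, via epoxy acetate 11 (not isolated), via silyl ether 12 (not isolated)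
Conditions: DMDO, acetone–CH2Cl2, 0 °C; evaporate; xylene, 140 °C; then 1 M HCl, THF, 0 °C
Reagents that add atoms: dimethyldioxirane, CC1(C)OO1
Why: Dioxirane epoxidation of the enol acetate occurs on the α‑face (the β‑face is screened by the syn‑axial C10 and C4 methyls and the 8β‑methyl), the thermal enol‑ester‑epoxide rearrangement (suprafacial 1,2‑acyloxy shift across the β‑face with inversion at C6) gives the axial 6β‑acetoxy ketone, and mild acid removes the TMS ether.

## Compound list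

1 | (−)‑sclareol, (13R)‑labd‑14‑ene‑8α,13‑diol | C=C[C@](C)(O)CC[C@H]1[C@](C)(O)CC[C@H]2C(C)(C)CCC[C@]12C | starting material
2 | 8α‑hydroxy‑14,15‑dinorlabdan‑13‑one | CC(=O)CC[C@H]1[C@](C)(O)CC[C@H]2C(C)(C)CCC[C@]12C | intermediate
3 | 14,15‑dinorlabd‑8‑en‑13‑one (5α‑H; 10β‑CH3) | CC(=O)CCC1=C(C)CC[C@H]2C(C)(C)CCC[C@]12C | intermediate
4 | 14,15‑dinorlabd‑8‑ene‑7,13‑dione | CC(=O)CCC1=C(C)C(=O)C[C@H]2C(C)(C)CCC[C@]12C | intermediate
5 | (13RS)‑13‑hydroxylabda‑8,14‑dien‑7‑one (about 1:1 at C13) | C=CC(C)(O)CCC1=C(C)C(=O)C[C@H]2C(C)(C)CCC[C@]12C | intermediate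
6 | (13RS)‑13‑hydroxy‑8α,15:9α,14‑dicyclolabdan‑7‑one (cyclobutane C8–C9–C14–C15 on the α‑face; 8β‑CH3; H‑14 cis to C10) | C1C(=O)[C@@]2(C)C[C@H]3[C@@]2(CCC3(C)O)[C@@]2(C)CCCC(C)(C)[C@H]12 | intermediate
7 | 8α,15:9α,14‑dicyclolabd‑12‑en‑7‑one | C1C(=O)[C@@]2(C)C[C@H]3[C@@]2(CC=C3C)[C@@]2(C)CCCC(C)(C)[C@H]12 | intermediate
8 | (13S)‑13‑hydroxy‑8α,15:9α,14‑dicyclolabdan‑7‑one (13‑OH cis to H‑14; 13‑CH3 cis to C15) | C1C(=O)[C@@]2(C)C[C@H]3[C@@]2(CC[C@]3(C)O)[C@@]2(C)CCCC(C)(C)[C@H]12 | intermediate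
9 | 13‑O‑trimethylsilyl ether of 8 | C1C(=O)[C@@]2(C)C[C@H]3[C@@]2(CC[C@]3(C)O[Si](C)(C)C)[C@@]2(C)CCCC(C)(C)[C@H]12 | intermediate
10 | 7‑acetoxy‑13‑(trimethylsilyloxy)‑8α,15:9α,14‑dicyclolabd‑6‑ene | C1=C(OC(C)=O)[C@@]2(C)C[C@H]3[C@@]2(CC[C@]3(C)O[Si](C)(C)C)[C@@]2(C)CCCC(C)(C)[C@H]12 | intermediate
11 | 7β‑acetoxy‑6α,7α‑epoxy‑13‑(trimethylsilyloxy)‑8α,15:9α,14‑dicyclolabdane | [C@H]12O[C@@]1(OC(C)=O)[C@@]3(C)C[C@H]4[C@@]3(CC[C@]4(C)O[Si](C)(C)C)[C@@]3(C)CCCC(C)(C)[C@H]23 | intermediate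
12 | 6β‑acetoxy‑13‑(trimethylsilyloxy)‑8α,15:9α,14‑dicyclolabdan‑7‑one | CC(=O)O[C@@H]1C(=O)[C@@]2(C)C[C@H]3[C@@]2(CC[C@]3(C)O[Si](C)(C)C)[C@@]2(C)CCCC(C)(C)[C@H]12 | intermediate
13 | CNP0330581.1, (5S,6S,8S,9S,10S,13S,14S)‑6β‑acetoxy‑13‑hydroxy‑8α,15:9α,14‑dicyclolabdan‑7‑one | CC(=O)O[C@@H]1C(=O)[C@@]2(C)C[C@H]3[C@@]2(CC[C@]3(C)O)[C@@]2(C)CCCC(C)(C)[C@H]12 | target

## Step count and risks

Total steps: 9. Longest linear sequence: 9 (1 → 13).

**Step 6.** The Burgess sulfamate of a tertiary cyclobutylcarbinol may ionise and trigger cyclobutane ring expansion, and the exo‑OH epimer can also eliminate towards C14. The fallback avoids the carbinol detour altogether. It sets out from ene‑dione 4: irradiation (350 nm, CH2Cl2 saturated with acetylene, −40 °C) gives, by intermolecular [2+2] on the α‑face, the cyclobutene diketone F1. SmI2/HMPA/t‑BuOH in THF then forms the C13 ketyl selectively at the unhindered methyl ketone, and 5‑exo ketyl–olefin cyclisation onto the strained cyclobutene (O–Sm anti to C15) closes ring D with the 13‑OH exo. This comes back to the route at 8.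

**Step 7.** Oxygen capture may not be face‑selective enough, and the cyclobutylcarbinyl radical can fragment. The fallback replaces the radical hydration by a polar sequence from 7. Epoxidation on the convex face (mCPBA, NaHCO3, CH2Cl2, 0 °C) gives the exo‑epoxide F2. LiEt3BH opens it at the secondary carbon C12 (leaving the exo tertiary 13‑OH) and also reduces the C7 ketone, giving the diol F3. Dess–Martin oxidation of the secondary 7‑OH returns to the route at 8.

**Step 9.** The acyloxy shift must deliver the ester to the most hindered face; retention (6α‑acetate) or collapse to the 6α‑hydroxy ketone are the likely failures. The fallback brings the oxygen in from the open face and inverts by reduction instead. From epoxy acetate 11, methanolysis (Et3N, MeOH, 0 °C) gives the 6α‑hydroxy ketone F4. Dess–Martin oxidation gives the 6,7‑dione F5. LiAlH(OtBu)3 at −78 °C attacks the less hindered C6 carbonyl from the α‑face to give the 6β‑hydroxy ketone F6. Ac2O/DMAP/pyridine then gives 12, where the route is rejoined before the acidic desilylation.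

## Further compounds

F1 | step 6 | 13,14‑seco‑8α,15:9α,14‑dicyclolabd‑14‑ene‑7,13‑dione (cyclobutene diketone) | C1C(=O)[C@@]2(C)C=C[C@@]2(CCC(C)=O)[C@@]2(C)CCCC(C)(C)[C@H]12
F2 | step 7 | 12,13‑exo‑epoxy‑8α,15:9α,14‑dicyclolabdan‑7‑one | C1C(=O)[C@@]2(C)C[C@H]3[C@@]2(C[C@H]4[C@]3(C)O4)[C@@]2(C)CCCC(C)(C)[C@H]12
F3 | step 7 | (13S)‑8α,15:9α,14‑dicyclolabdane‑7,13‑diol (C7 configuration immaterial) | C1C(O)[C@@]2(C)C[C@H]3[C@@]2(CC[C@]3(C)O)[C@@]2(C)CCCC(C)(C)[C@H]12
F4 | step 9 | 6α‑hydroxy‑13‑(trimethylsilyloxy)‑8α,15:9α,14‑dicyclolabdan‑7‑one | O[C@H]1C(=O)[C@@]2(C)C[C@H]3[C@@]2(CC[C@]3(C)O[Si](C)(C)C)[C@@]2(C)CCCC(C)(C)[C@H]12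
F5 | step 9 | 13‑(trimethylsilyloxy)‑8α,15:9α,14‑dicyclolabdane‑6,7‑dione | O=C1C(=O)[C@@]2(C)C[C@H]3[C@@]2(CC[C@]3(C)O[Si](C)(C)C)[C@@]2(C)CCCC(C)(C)[C@H]12
F6 | step 9 | 6β‑hydroxy‑13‑(trimethylsilyloxy)‑8α,15:9α,14‑dicyclolabdan‑7‑one | O[C@@H]1C(=O)[C@@]2(C)C[C@H]3[C@@]2(CC[C@]3(C)O[Si](C)(C)C)[C@@]2(C)CCCC(C)(C)[C@H]12
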